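**Strategy.** The plan rests on disconnecting ring C (C15, C16, C21–C24; numbering in the remark below) to a 3-ethoxycyclobutenone that is spiro-fused at C21 to the tetralin formed by rings B and D. Heating opens this four-membered ring (C21–C24) to a dienylketene that closes onto C15. Ring C, with oxygen on C22 and C24 and hydrogen on C23, and the dihydrophenalene core thus arise in one operation. The precursor already holds the ten-membered diaryl ether ring and all three stereocentres, which come from an asymmetric coumarin reduction (C18) and an Ireland–Claisen rearrangement (C19, C2). Ether cleavage and dehydrogenation across C20–C21 then give the quinone methide.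

Key step: step 16

Remark (numbering): carbons are numbered along the target SMILES: C1 (methyl on C2), C2, C3, C4 (ketone), C5–C10 (ring A; C6 bears OH, C10 the ether oxygen O11), C12–C17 (ring B; C14 bears OH), C18 (bears a methyl), C19, C20 (bears the 2,6-dioxygenated phenyl group, "Ar"), C21, C22 (OH), C23 (H), C24 (C=O). Ring C = C15, C16, C21–C24; ring D = C16–C21; the ten-membered ring = C2, C3, C4, C5, C10, O11, C12, C17, C18, C19.

Remark (assumption 1): C20 and C21 are formed without control in step 11 and carried as epimer mixtures (no descriptor in the SMILES), because steps 16 and 18 make both sp2.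

Remark (assumption 2): the target is taken as the drawn tautomer of its vinylogous acid; in step 2 the antipodal ligand is used if the sense of induction proves opposite.

Step 1
Reactants: 1 3-bromo-5-methoxyphenol; 2 ethyl acetoacetate
Product: 3 5-bromo-7-methoxy-4-methyl-2H-chromen-2-one
Conditions: MeSO3H, 40 °C
Reagents that add atoms: none
Why: Pechmann condensation, in which the new C–C bond should form ortho to OH and para to OMe (future C17), placing Br on the future C16 and the lactone oxygen on the future C12; no stereocentre.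

Step 2
Reactants: 3 5-bromo-7-methoxy-4-methyl-2H-chromen-2-one
Product: 4 (4R)-5-bromo-7-methoxy-4-methyl-3,4-dihydro-2H-chromen-2-one
Conditions: Cu(OAc)2 (3 mol %), (S)-DTBM-SEGPHOS (3 mol %), (EtO)2MeSiH, t-BuOH, toluene, 0 °C
Reagents that add atoms: none
Why: Copper hydride-catalysed asymmetric conjugate reduction of a β,β-disubstituted unsaturated lactone, in which the chiral bisphosphine–copper hydride delivers hydride to one face of C18 and sets it as R.

Step 3
Reactants: 5 3-fluoroanisole; 6 (E)-crotonaldehyde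
Product: 8 (±)-(E)-1-(2-fluoro-6-methoxyphenyl)but-2-en-1-ol, via aryllithium 7 (not isolated)
Conditions: n-BuLi, THF, −78 °C; then 6, −78 °C; H2O
Reagents that add atoms: none
Why: Directed ortho-lithiation at the position flanked by F and OMe, then 1,2-addition to the enal; the carbinol centre forms racemic and is resolved in step 4.

Step 4
Reactants: 8 (±)-(E)-1-(2-fluoro-6-methoxyphenyl)but-2-en-1-ol
Product: 9 (1S,2E)-1-(2-fluoro-6-methoxyphenyl)but-2-en-1-ol
Conditions: Ti(OiPr)4, L-(+)-diisopropyl tartrate, t-BuOOH (0.6 equiv), 4 Å MS, CH2Cl2, −20 °C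
Reagents that add atoms: none
Why: Sharpless kinetic resolution of a secondary (E)-allylic alcohol; with the L-(+)-tartrate the (R)-enantiomer should be epoxidised faster, so the (S)-alcohol is recovered.

Step 5
Reactants: 4 (4R)-5-bromo-7-methoxy-4-methyl-3,4-dihydro-2H-chromen-2-one; 9 (1S,2E)-1-(2-fluoro-6-methoxyphenyl)but-2-en-1-ol
Product: 11 (1S,2E)-1-(2-fluoro-6-methoxyphenyl)but-2-en-1-yl (3R)-3-[2-bromo-4-methoxy-6-(methoxymethoxy)phenyl]butanoate, via sodium phenoxide 10 (not isolated)
Conditions: 9, NaH, THF, 0 °C; 4, 0 °C → rt; then MOMCl, 0 °C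
Reagents that add atoms: chloromethyl methyl ether (MOMCl), COCCl
Why: Transesterification of the aryl lactone by the alkoxide (phenoxide is the better leaving group) followed by Williamson O-alkylation of the released C12 phenoxide in the same flask; neither C18 nor the carbinol centre is touched.

Step 6
Reactants: 11 (1S,2E)-1-(2-fluoro-6-methoxyphenyl)but-2-en-1-yl (3R)-3-[2-bromo-4-methoxy-6-(methoxymethoxy)phenyl]butanoate
Product: 14 (2R,3S,4E)-2-{(1R)-1-[2-bromo-4-methoxy-6-(methoxymethoxy)phenyl]ethyl}-5-(2-fluoro-6-methoxyphenyl)-3-methylpent-4-enoic acid, via silyl ketene acetal 12 (not isolated), via trimethylsilyl ester 13 (not isolated)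
Conditions: LiN(iPr)2, THF, −78 °C; Me3SiCl, −78 → 60 °C; H2O (pH 5)
Reagents that add atoms: none
Why: Ireland–Claisen rearrangement, in which LiN(iPr)2 in THF without polar cosolvent gives the ketene acetal with C18 cis to the allylic oxygen, and the chair transition state with the aryl group of the (S)-carbinol equatorial transfers chirality to C19 (R) and C2 (S) and leaves an (E)-styrene.

Step 7
Reactants: 14 (2R,3S,4E)-2-{(1R)-1-[2-bromo-4-methoxy-6-(methoxymethoxy)phenyl]ethyl}-5-(2-fluoro-6-methoxyphenyl)-3-methylpent-4-enoic acid; 15 mono-tert-butyl malonate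
Product: 17 tert-butyl (4R,5S,6E)-4-{(1R)-1-[2-bromo-4-methoxy-6-(methoxymethoxy)phenyl]ethyl}-7-(2-fluoro-6-methoxyphenyl)-5-methyl-3-oxohept-6-enoate, via acyl imidazolide 16 (not isolated)
Conditions: CDI, THF, rt; then 15, MgCl2, Et3N, THF, 45 °C
Reagents that add atoms: none
Why: Masamune–Brooks homologation, in which the magnesium enolate of the malonate half-ester is C-acylated by the acyl imidazolide and decarboxylates under near-neutral conditions that should leave C19 intact.

Step 8
Reactants: 17 tert-butyl (4R,5S,6E)-4-{(1R)-1-[2-bromo-4-methoxy-6-(methoxymethoxy)phenyl]ethyl}-7-(2-fluoro-6-methoxyphenyl)-5-methyl-3-oxohept-6-enoate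
Product: 18 tert-butyl (3R,4R)-3-[(2S,3E)-4-(2-fluoro-6-methoxyphenyl)but-3-en-2-yl]-2-hydroxy-7-methoxy-5-(methoxymethoxy)-4-methyl-3,4-dihydronaphthalene-1-carboxylate (enol form)
Conditions: CuI (10 mol %), L-proline (20 mol %), Cs2CO3, DMSO, 60 °C
Reagents that add atoms: none
Why: Copper-catalysed intramolecular C-arylation of the β-keto ester (Hurtley type) joins C21 to C16 and closes six-membered ring D; the product rests as the conjugated enol, and carbonate does not epimerise C18 or C19.

Step 9
Reactants: 18 tert-butyl (3R,4R)-3-[(2S,3E)-4-(2-fluoro-6-methoxyphenyl)but-3-en-2-yl]-2-hydroxy-7-methoxy-5-(methoxymethoxy)-4-methyl-3,4-dihydronaphthalene-1-carboxylate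
Product: 19 enol triflate of 18 (C20–OSO2CF3, C20=C21)
Conditions: NaH, PhNTf2, THF, 0 °C → rt
Reagents that add atoms: N-phenylbis(trifluoromethanesulfonimide), O=S(=O)(N(c1ccccc1)S(=O)(=O)C(F)(F)F)C(F)(F)F
Why: O-sulfonylation of the β-keto ester enolate, which can form only towards C21.

Step 10
Reactants: 19 enol triflate of 18; 20 (2,6-dimethoxyphenyl)boronic acid
Product: 21 tert-butyl (3R,4R)-2-(2,6-dimethoxyphenyl)-3-[(2S,3E)-4-(2-fluoro-6-methoxyphenyl)but-3-en-2-yl]-7-methoxy-5-(methoxymethoxy)-4-methyl-3,4-dihydronaphthalene-1-carboxylate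
Conditions: Pd(OAc)2 (5 mol %), SPhos (10 mol %), K3PO4, toluene/H2O, 90 °C
Reagents that add atoms: none
Why: Suzuki–Miyaura coupling of an activated β-carboxy enol triflate, with a biaryl phosphine suited to the doubly ortho-substituted boronic acid, installs Ar on C20.

Step 11
Reactants: 21 tert-butyl (3R,4R)-2-(2,6-dimethoxyphenyl)-3-[(2S,3E)-4-(2-fluoro-6-methoxyphenyl)but-3-en-2-yl]-7-methoxy-5-(methoxymethoxy)-4-methyl-3,4-dihydronaphthalene-1-carboxylate
Product: 22 tert-butyl (3R,4R)-2-(2,6-dimethoxyphenyl)-3-[(2S,3E)-4-(2-fluoro-6-methoxyphenyl)but-3-en-2-yl]-7-methoxy-5-(methoxymethoxy)-4-methyl-1,2,3,4-tetrahydronaphthalene-1-carboxylate (C20/C21 epimers)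
Conditions: Mg turnings, MeOH, rt → 40 °C
Reagents that add atoms: none
Why: Dissolving-metal conjugate reduction of the aryl-conjugated unsaturated ester by electron transfer; the isolated styrene, aryl fluoride and tert-butyl ester should be inert, and C20 and C21 need no control.

Step 12
Reactants: 22 tert-butyl tetralin-1-carboxylate with (E)-styrene side chain
Product: 23 tert-butyl (3R,4R)-2-(2,6-dimethoxyphenyl)-3-[(2S)-4-(2-fluoro-6-methoxyphenyl)-4-oxobutan-2-yl]-7-methoxy-5-(methoxymethoxy)-4-methyl-1,2,3,4-tetrahydronaphthalene-1-carboxylate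
Conditions: FeCl2 (cat.), neocuproine (cat.), PhSiH3, air, EtOH, 60 °C
Reagents that add atoms: dioxygen (air), O=O
Why: Iron hydride-initiated Wacker-type oxidation (hydrogen-atom transfer of Mukaiyama type), in which a hydrogen atom adds to C3 and the benzylic C4 radical is trapped by O2 and collapses to the aryl ketone.

Step 13
Reactants: 23 tert-butyl ester and MOM ether of the keto tetralin
Product: 24 (3R,4R)-2-(2,6-dimethoxyphenyl)-3-[(2S)-4-(2-fluoro-6-methoxyphenyl)-4-oxobutan-2-yl]-5-hydroxy-7-methoxy-4-methyl-1,2,3,4-tetrahydronaphthalene-1-carboxylic acid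
Conditions: CF3CO2H, CH2Cl2, 0 °C → rt
Reagents that add atoms: none
Why: Acidolysis removes the tert-butyl ester and the MOM acetal in one operation and leaves the methyl ethers and the ketone untouched.

Step 14
Reactants: 24 phenol acid with 2-fluoroaryl ketone
Product: 25 macrocyclic keto acid (24 with O12 bonded to C10 of ring A in place of F; 2S,18R,19R)
Conditions: Cs2CO3, DMF (0.002 M), 90 °C
Reagents that add atoms: none
Why: Intramolecular SNAr etherification, in which the C12 phenoxide displaces fluoride at C10 (activated by the ortho ketone C4) under high dilution to close the ten-membered ring.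

Step 15
Reactants: 25 macrocyclic keto acid; 26 ethoxyacetylene
Product: 29 spirocyclobutenone (3-ethoxycyclobut-2-en-1-one spiro-fused at its C4 = C21 to ring D of the macrocyclic tetralin), via acid chloride 27 (not isolated), via ketene 28 (not isolated)
Conditions: (COCl)2, DMF (cat.), CH2Cl2, 0 °C → rt, evaporate; then 26 (3 equiv), Et3N, toluene, 0 → 40 °C
Reagents that add atoms: none
Why: Dehydrochlorination to the aryl(alkyl)ketene and regioselective [2+2] cycloaddition with the ynol ether (ketene carbon C24 to the alkyne CH, C21 to the ethoxy-bearing carbon) should give the 3-ethoxycyclobutenone; the spiro centre C21 forms without control because step 16 removes it.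

Step 16
Reactants: 29 spirocyclobutenone
Product: 32 macrocyclic 22-ethoxy-24-hydroxy-dihydrophenalene (rings B, C, D; methyl ethers on O6, O14 and both Ar oxygens; 2S,18R,19R), via dienylketene 30 (not isolated), via cyclohexadienone 31 (not isolated)
Conditions: toluene (degassed, 0.01 M), 110 °C
Reagents that add atoms: none
Why: Heating should trigger conrotatory 4π electrocyclic opening of the cyclobutenone (C21–C24 cleaved) to dienylketene 30, whose ketene carbon C24 bonds to C15 of ring B in a 6π electrocyclisation (31), and tautomerisation restores aromaticity to give naphthol 32; the closest known reaction type is the thermal rearrangement of 4-aryl-cyclobutenones to 1-naphthols, the second stage of the ketene–alkyne benzannulation. Ring C is thus closed by a thermally allowed disrotatory 6π electrocyclisation rather than a polar exo or endo attack, and it grows from four atoms (C21–C24) to six by taking in C15 and C16. No stereocentre is formed: the uncontrolled spiro centre C21 becomes aromatic, while C2, C18 and C19 are remote and unaffected. The step needs site selectivity (C15 is the only free position ortho to C16, since C17 belongs to ring D), a fixed oxygen pattern (ethoxy on C22 and the ketene oxygen as O24, both set by the cyclobutenone) and the opening mode that turns the aryl carbon C16 inward. The last should be secured because the opening is reversible, so the unproductive rotamer returns to 29, and because the bulky C20 substituent prefers outward rotation; a 1,5-hydrogen shift from C20 is the main competing path.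

Step 17
Reactants: 32 macrocyclic 22-ethoxy-24-hydroxy-dihydrophenalene
Product: 33 hexaphenol (32 with all five alkyl ethers cleaved; C20–H retained)
Conditions: BBr3, CH2Cl2, −78 °C → rt; then H2O (argon)
Reagents that add atoms: none
Why: Lewis acid-mediated cleavage of the four methyl ethers and the ethyl ether; the diaryl ether, the ketone and the three stereocentres should not be affected.

Step 18
Reactants: 33 hexaphenol
Product: 34 CNP0225737.1 (target)
Conditions: DDQ (1.0 equiv), THF, −20 → 0 °C
Reagents that add atoms: none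
Why: Dehydrogenation of a para-hydroxybenzylic C–H (hydride abstraction from C20, loss of the O24 proton) should give the quinone methide C24=O/C21=C20; one equivalent at low temperature limits further dehydrogenation at C18–C19.

**Compound list**

1 | 3-bromo-5-methoxyphenol | COc1cc(O)cc(Br)c1 | starting material
2 | ethyl acetoacetate | CCOC(=O)CC(C)=O | starting material
3 | 5-bromo-7-methoxy-4-methyl-2H-chromen-2-one | CC1=CC(=O)Oc2cc(OC)cc(Br)c12 | intermediate
4 | (4R)-5-bromo-7-methoxy-4-methyl-3,4-dihydro-2H-chromen-2-one | C[C@@H]1CC(=O)Oc2cc(OC)cc(Br)c12 | intermediate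
5 | 3-fluoroanisole | COc1cccc(F)c1 | starting material
6 | (E)-crotonaldehyde | C/C=C/C=O | starting material
7 | (2-fluoro-6-methoxyphenyl)lithium | COc1cccc(F)c1[Li] | intermediate (not isolated)
8 | (±)-(E)-1-(2-fluoro-6-methoxyphenyl)but-2-en-1-ol | C/C=C/C(O)c1c(F)cccc1OC | intermediate
9 | (1S,2E)-1-(2-fluoro-6-methoxyphenyl)but-2-en-1-ol | C/C=C/[C@H](O)c1c(F)cccc1OC | intermediate
10 | sodium phenoxide of (1S,2E)-1-(2-fluoro-6-methoxyphenyl)but-2-en-1-yl (3R)-3-(2-bromo-6-hydroxy-4-methoxyphenyl)butanoate | C/C=C/[C@H](OC(=O)C[C@@H](C)c1c(Br)cc(OC)cc1[O-])c1c(F)cccc1OC.[Na+] | intermediate (not isolated)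
11 | (1S,2E)-1-(2-fluoro-6-methoxyphenyl)but-2-en-1-yl (3R)-3-[2-bromo-4-methoxy-6-(methoxymethoxy)phenyl]butanoate | C/C=C/[C@H](OC(=O)C[C@@H](C)c1c(Br)cc(OC)cc1OCOC)c1c(F)cccc1OC | intermediate
12 | (E)-trimethylsilyl ketene acetal of 11 (C18 cis to the allylic oxygen) | C/C=C/[C@H](O/C(O[Si](C)(C)C)=C\[C@@H](C)c1c(Br)cc(OC)cc1OCOC)c1c(F)cccc1OC | intermediate (not isolated)
13 | trimethylsilyl ester of 14 | C[Si](C)(C)OC(=O)[C@@H]([C@@H](C)c1c(Br)cc(OC)cc1OCOC)[C@@H](C)/C=C/c1c(F)cccc1OC | intermediate (not isolated)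
14 | (2R,3S,4E)-2-{(1R)-1-[2-bromo-4-methoxy-6-(methoxymethoxy)phenyl]ethyl}-5-(2-fluoro-6-methoxyphenyl)-3-methylpent-4-enoic acid | OC(=O)[C@@H]([C@@H](C)c1c(Br)cc(OC)cc1OCOC)[C@@H](C)/C=C/c1c(F)cccc1OC | intermediate
15 | mono-tert-butyl malonate (3-tert-butoxy-3-oxopropanoic acid) | CC(C)(C)OC(=O)CC(O)=O | starting material
16 | imidazolide of 14 | O=C(n1ccnc1)[C@@H]([C@@H](C)c1c(Br)cc(OC)cc1OCOC)[C@@H](C)/C=C/c1c(F)cccc1OC | intermediate (not isolated)
17 | tert-butyl (4R,5S,6E)-4-{(1R)-1-[2-bromo-4-methoxy-6-(methoxymethoxy)phenyl]ethyl}-7-(2-fluoro-6-methoxyphenyl)-5-methyl-3-oxohept-6-enoate | CC(C)(C)OC(=O)CC(=O)[C@@H]([C@@H](C)c1c(Br)cc(OC)cc1OCOC)[C@@H](C)/C=C/c1c(F)cccc1OC | intermediate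
18 | tert-butyl (3R,4R)-3-[(2S,3E)-4-(2-fluoro-6-methoxyphenyl)but-3-en-2-yl]-2-hydroxy-7-methoxy-5-(methoxymethoxy)-4-methyl-3,4-dihydronaphthalene-1-carboxylate (enol of the ring D β-keto ester) | CC(C)(C)OC(=O)C1=C(O)[C@H]([C@@H](C)/C=C/c3c(F)cccc3OC)[C@@H](C)c2c(OCOC)cc(OC)cc12 | intermediate
19 | enol triflate of 18 (2-trifluoromethanesulfonyloxy) | CC(C)(C)OC(=O)C1=C(OS(=O)(=O)C(F)(F)F)[C@H]([C@@H](C)/C=C/c3c(F)cccc3OC)[C@@H](C)c2c(OCOC)cc(OC)cc12 | intermediate
20 | (2,6-dimethoxyphenyl)boronic acid | COc1cccc(OC)c1B(O)O | starting material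
21 | tert-butyl (3R,4R)-2-(2,6-dimethoxyphenyl)-3-[(2S,3E)-4-(2-fluoro-6-methoxyphenyl)but-3-en-2-yl]-7-methoxy-5-(methoxymethoxy)-4-methyl-3,4-dihydronaphthalene-1-carboxylate | CC(C)(C)OC(=O)C1=C(c3c(OC)cccc3OC)[C@H]([C@@H](C)/C=C/c4c(F)cccc4OC)[C@@H](C)c2c(OCOC)cc(OC)cc12 | intermediate
22 | tert-butyl (3R,4R)-2-(2,6-dimethoxyphenyl)-3-[(2S,3E)-4-(2-fluoro-6-methoxyphenyl)but-3-en-2-yl]-7-methoxy-5-(methoxymethoxy)-4-methyl-1,2,3,4-tetrahydronaphthalene-1-carboxylate (C20/C21 epimers) | CC(C)(C)OC(=O)C1C(c3c(OC)cccc3OC)[C@H]([C@@H](C)/C=C/c4c(F)cccc4OC)[C@@H](C)c2c(OCOC)cc(OC)cc12 | intermediate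
23 | tert-butyl (3R,4R)-2-(2,6-dimethoxyphenyl)-3-[(2S)-4-(2-fluoro-6-methoxyphenyl)-4-oxobutan-2-yl]-7-methoxy-5-(methoxymethoxy)-4-methyl-1,2,3,4-tetrahydronaphthalene-1-carboxylate | CC(C)(C)OC(=O)C1C(c3c(OC)cccc3OC)[C@H]([C@@H](C)CC(=O)c4c(F)cccc4OC)[C@@H](C)c2c(OCOC)cc(OC)cc12 | intermediate
24 | (3R,4R)-2-(2,6-dimethoxyphenyl)-3-[(2S)-4-(2-fluoro-6-methoxyphenyl)-4-oxobutan-2-yl]-5-hydroxy-7-methoxy-4-methyl-1,2,3,4-tetrahydronaphthalene-1-carboxylic acid | OC(=O)C1C(c3c(OC)cccc3OC)[C@H]([C@@H](C)CC(=O)c4c(F)cccc4OC)[C@@H](C)c2c(O)cc(OC)cc12 | intermediate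
25 | macrocyclic keto acid: tetralin-1-carboxylic acid (C21) bearing the ten-membered diaryl ether ketone ring, O6/O14/Ar-O methyl ethers (2S,18R,19R) | OC(=O)C1C(c3c(OC)cccc3OC)[C@H]4[C@@H](C)c2c(Oc5cccc(OC)c5C(=O)C[C@@H]4C)cc(OC)cc12 | intermediate
26 | ethoxyacetylene (ethoxyethyne) | CCOC#C | starting material
27 | acid chloride of 25 | ClC(=O)C1C(c3c(OC)cccc3OC)[C@H]4[C@@H](C)c2c(Oc5cccc(OC)c5C(=O)C[C@@H]4C)cc(OC)cc12 | intermediate (not isolated)
28 | ketene from 27 (C21=C24=O) | O=C=C1C(c3c(OC)cccc3OC)[C@H]4[C@@H](C)c2c(Oc5cccc(OC)c5C(=O)C[C@@H]4C)cc(OC)cc12 | intermediate (not isolated)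
29 | spirocyclobutenone: 3-ethoxycyclobut-2-en-1-one (C24=O, C23H=C22–OEt) spiro-fused at C21 to ring D of the macrocyclic tetralin | CCOC1=CC(=O)C12C(c3c(OC)cccc3OC)[C@H]4[C@@H](C)c5c(Oc6cccc(OC)c6C(=O)C[C@@H]4C)cc(OC)cc25 | intermediate
30 | dienylketene O=C24=C23H–C22(OEt)=C21 with C16 cis to C23 | O=C=C/C(OCC)=C1/C(c3c(OC)cccc3OC)[C@H]4[C@@H](C)c2c(Oc5cccc(OC)c5C(=O)C[C@@H]4C)cc(OC)cc12 | intermediate (not isolated)
31 | cyclohexadienone from 6π closure (C24–C15 bond formed, C15 sp3, ring B dearomatised) | CCOC1=CC(=O)C2C(OC)=CC3Oc4cccc(OC)c4C(=O)C[C@H](C)[C@H]5C(c6c(OC)cccc6OC)C1=C2C=3[C@@H]5C | intermediate (not isolated)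
32 | macrocyclic 2,3-dihydro-1H-phenalene: C24–OH, C22–OEt, methyl ethers on O6, O14 and both Ar oxygens, C20 sp3 (2S,18R,19R) | CCOc1cc(O)c2c(OC)cc3Oc4cccc(OC)c4C(=O)C[C@H](C)[C@H]5C(c6c(OC)cccc6OC)c1c2c3[C@@H]5C | intermediate
33 | hexaphenol (32 with all alkyl ethers cleaved; leuco form of the target) | Oc1cc(O)c2c(O)cc3Oc4cccc(O)c4C(=O)C[C@H](C)[C@H]5C(c6c(O)cccc6O)c1c2c3[C@@H]5C | intermediate
34 | CNP0225737.1 | C[C@H]1CC(=O)c2c(O)cccc2Oc2cc(O)c3c4c2[C@H](C)[C@@H]1C(c1c(O)cccc1O)=C4C(O)=CC3=O | target

**Total step count:** 18. **Longest linear sequence:** 16 (steps 1, 2 and 5–18; the branch through steps 3 and 4 joins in step 5).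

**Steps most likely to fail**

Step 16. The dienylketene may drain away through the rotamer that has C20 turned inward, by a 1,5-hydrogen shift from C20 to the ketene carbon, or through ketene oligomerisation, before the electrocyclisation onto C15 occurs. The fallback builds the same ring without a four-membered ring; it sets out from 25 and comes back at 33. Acid 25 is homologated with 15 (CDI; MgCl2, Et3N) to the tert-butyl 3-oxobutanoate F1, in which the former carboxyl carbon becomes C22. P2O5 in MeSO3H should cleave the ester and close C24 onto C15 by Friedel–Crafts acylation (the only free position ortho to C16, activated by O14 and O12); enolisation gives the naphthalene-1,3-diol F2. BBr3 then gives 33.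

Step 14. The ten-membered closure may lose to intermolecular etherification, or the tetralin with its undefined C20/C21 centres may hold the C12 phenoxide away from C10. The fallback postpones the etherification until the rigid dihydrophenalene exists; it sets out from 24 and comes back at 32. Compound 24 is silylated on both acidic oxygens (TBSCl, imidazole) to the bis-silyl derivative F3. (COCl)2 with catalytic DMF should convert the silyl ester directly into the acid chloride, which with Et3N and 26 gives the spirocyclobutenone silyl ether F4. Thermolysis as in step 16 gives the naphthol silyl ether F5. CsF in DMF at high dilution removes the silyl group, and the C12 phenoxide closes the ether to give 32; the O24 naphthoxide cannot reach C10.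

Step 18. The free hexaphenol may be over-oxidised (dehydrogenation at C18–C19 to the fully aromatic phenalenone) or undergo oxidative coupling at C23 before the quinone methide is secured. The fallback inverts the order of the last two operations; it sets out from 32 and comes back at 34. DDQ (1 equiv) on 32, in which only O24 is free, should give the quinone methide pentaether F6, and BBr3 at −78 °C with cold NaHCO3 work-up then cleaves the ethers to 34.

**Further compounds**

F1 | step 16 | tert-butyl 4-(macrocyclic tetralin-1-yl)-3-oxobutanoate (C21–C22(=O)–C23H2–C24O2tBu) | CC(C)(C)OC(=O)CC(=O)C1C(c3c(OC)cccc3OC)[C@H]4[C@@H](C)c2c(Oc5cccc(OC)c5C(=O)C[C@@H]4C)cc(OC)cc12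
F2 | step 16 | naphthalene-1,3-diol analogue of 32 (C22–OH and C24–OH free, four methyl ethers) | Oc1cc(O)c2c(OC)cc3Oc4cccc(OC)c4C(=O)C[C@H](C)[C@H]5C(c6c(OC)cccc6OC)c1c2c3[C@@H]5C
F3 | step 14 | bis(tert-butyldimethylsilyl) derivative of 24 (silyl ester and C12 silyl ether) | CC(C)(C)[Si](C)(C)OC(=O)C1C(c3c(OC)cccc3OC)[C@H]([C@@H](C)CC(=O)c4c(F)cccc4OC)[C@@H](C)c2c(O[Si](C)(C)C(C)(C)C)cc(OC)cc12
F4 | step 14 | open-chain spirocyclobutenone with C12 silyl ether and 2-fluoroaryl ketone | CCOC1=CC(=O)C12C(c3c(OC)cccc3OC)[C@H]([C@@H](C)CC(=O)c4c(F)cccc4OC)[C@@H](C)c5c(O[Si](C)(C)C(C)(C)C)cc(OC)cc25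
F5 | step 14 | open-chain dihydrophenalene naphthol with C12 silyl ether and 2-fluoroaryl ketone | CCOc1cc(O)c2c(OC)cc(O[Si](C)(C)C(C)(C)C)c3c2c1C(c4c(OC)cccc4OC)[C@H]([C@@H](C)CC(=O)c5c(F)cccc5OC)[C@H]3C
F6 | step 18 | quinone methide pentaether (target with O6, O14 and both Ar oxygens methylated and O22 ethylated) | C[C@H]1CC(=O)c2c(OC)cccc2Oc2cc(OC)c3c4c2[C@H](C)[C@@H]1C(c1c(OC)cccc1OC)=C4C(OCC)=CC3=O
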